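**Retrosynthetic overview**
1. Side chain: C15=C16 by Horner–Wadsworth–Emmons reaction of a cis-fused α-phosphono γ-lactone with dienal 35; the lactone comes from carbenoid C–H insertion at C14 (sets C14), and C26–OH from hydroxyl-directed ketone reduction.
2. Tetrasubstituted enal: a temporary oxepine (carbenoid O–H insertion, then intramolecular HWE onto the C7 ketone) locks the enol oxygen cis to C6; stereoretentive nickel-catalysed C–O to C–CH3 exchange opens it and frees the hydroxypropyl chain.
3. Key step: one Prins–semipinacol cascade of a silylene-tethered (Z)-alkenyl cyclobutanol aldehyde forms ring B and the spiro cyclopentanone together and sets C6 and C11 from C10.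
4. Cascade substrate: geraniol (Sharpless epoxidation sets C10), then epoxy chloride, tertiary alkynol, directed trans-hydrostannation, alkenyllithium plus cyclobutanone.
5. Ring order: cyclobutane (bought); ring B and cyclopentane simultaneously (step 8); temporary oxepine (closed step 14, opened step 16); temporary γ-lactone (closed step 21, opened step 25).

Assumption: atoms carry iridal-type labels (C1 = CHO; C2 bears CH3; C3–C5 = hydroxypropyl chain with OH on C3; C6–C11 = ring B with C11 the spiro atom; C12–C14 and C26 = cyclopentane, C26 the carbinol; C15 bears C27H2OH; C16 onward = trienyl chain); 4, 19, 26 and 33 are taken as purchasable; the C7 carbinol of 14 is drawn as the expected equatorial epimer and either epimer gives 15.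

**Step 1**
Reactants: 1 geraniol
Product: 2 (2S,3S)-2,3-epoxygeraniol
Conditions: Ti(OiPr)4 (5 mol %), L-(+)-diethyl tartrate (7 mol %), t-BuOOH, 4 Å MS, CH2Cl2, −20 °C
Reagents that add atoms: tert-butyl hydroperoxide CC(C)(C)OO
Why: Sharpless asymmetric epoxidation of the allylic alcohol, in which the L-(+)-tartrate catalyst delivers oxygen to one alkene face and so sets the future C10 carbinol centre (3S), the remote trisubstituted alkene being untouched.

**Step 2**
Reactants: 2 (2S,3S)-2,3-epoxygeraniol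
Product: 3 (2R,3S)-2-(chloromethyl)-3-methyl-3-(4-methylpent-3-en-1-yl)oxirane
Conditions: PPh3, CCl4, NaHCO3, reflux
Reagents that add atoms: carbon tetrachloride ClC(Cl)(Cl)Cl
Why: Appel chlorination of the primary alcohol under neutral conditions leaves the epoxide and both stereocentres intact (the C2 descriptor changes by priority only).

**Step 3**
Reactants: 3 epoxy chloride; 4 benzyl 3-bromopropyl ether
Product: 6 (6S)-1-(benzyloxy)-6,10-dimethylundec-9-en-4-yn-6-ol, via dilithium alkynide alkoxide 5 (not isolated)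
Conditions: n-BuLi (3.2 equiv), THF, −40 °C; then 4, DMPU, −40 → 25 °C
Reagents that add atoms: none
Why: Base-induced double elimination of the 2,3-epoxy chloride (epoxide opening, then dehydrochlorination) gives the tertiary propargylic alkoxide/acetylide without touching the C–O stereocentre, and the acetylide is C-alkylated by the primary bromide.

**Step 4**
Reactants: 6 (6S)-alkynol
Product: 7 (4Z,6S)-1-(benzyloxy)-6,10-dimethyl-5-(tributylstannyl)undeca-4,9-dien-6-ol
Conditions: Bu3SnH (1.1 equiv), [Cp*RuCl]4 (2.5 mol %), CH2Cl2, 25 °C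
Reagents that add atoms: tributyltin hydride CCCC[SnH](CCCC)CCCC
Why: Hydroxyl-directed ruthenium-catalysed trans-hydrostannation, in which hydrogen bonding of the tertiary OH to Ru–Cl places tin on the proximal alkyne carbon and H trans to it, fixing the alkene geometry (chain cis to tin) that step 8 needs.

**Step 5**
Reactants: 7 alkenylstannane; 8 cyclobutanone
Product: 10 1-[(4Z,6S)-1-(benzyloxy)-6-hydroxy-6,10-dimethylundeca-4,9-dien-5-yl]cyclobutan-1-ol, via dilithium alkenyl alkoxide 9 (not isolated)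
Conditions: MeLi (2.2 equiv), THF, −78 → −20 °C; then 8, −78 °C
Reagents that add atoms: none
Why: Tin–lithium exchange occurs with retention at the alkenyl carbon and the alkenyllithium adds 1,2 to the strained ketone, so the cyclobutanol ends up cis to the C5 chain.

**Step 6**
Reactants: 10 diol
Product: 11 (8S,9Z)-9-[4-(benzyloxy)butylidene]-8-methyl-8-(4-methylpent-3-en-1-yl)-6,6-di(propan-2-yl)-5,7-dioxa-6-silaspiro[3.5]nonane
Conditions: (i-Pr)2Si(OTf)2, 2,6-lutidine, CH2Cl2, 0 °C
Reagents that add atoms: diisopropylsilyl bis(trifluoromethanesulfonate) CC(C)[Si](OS(=O)(=O)C(F)(F)F)(OS(=O)(=O)C(F)(F)F)C(C)C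
Why: Silylene protection of the 1,3-diol ties both tertiary allylic oxygens into a six-membered ring, which holds their C–O bonds in the alkene plane (no ionisation) and fixes the C10–O bond syn to the cyclobutane for facial control in step 8.

**Step 7**
Reactants: 11 silylene
Product: 12 3-[(8S,9Z)-9-[4-(benzyloxy)butylidene]-8-methyl-6,6-di(propan-2-yl)-5,7-dioxa-6-silaspiro[3.5]nonan-8-yl]propanal
Conditions: OsO4 (2 mol %), NaIO4, 2,6-lutidine, dioxane/H2O, 25 °C
Reagents that add atoms: osmium tetroxide O=[Os](=O)(=O)=O (catalytic oxygen carrier); sodium periodate [Na+].[O-]I(=O)(=O)=O (terminal oxidant)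
Why: Lemieux–Johnson cleavage is selective for the unhindered prenyl-type alkene, because the other alkene is flanked by two quaternary carbons inside the silylene ring.

**Step 8**
Reactants: 12 aldehyde
Product: 14 (5R,6S,9S,10S)-10-[3-(benzyloxy)propyl]-6,9-dihydroxy-6-methylspiro[4.5]decan-1-one, via chlorosilyl ether 13 (not isolated)
Conditions: SnCl4 (1.2 equiv), CH2Cl2, −78 °C; then aq. HF, MeCN, 0 °C
Reagents that add atoms: none
Why: Proposed new method: the SnCl4-bound aldehyde attacks C6 of the alkene through a chair transition state (Prins cyclization) and the developing C11 cation is quenched by anti 1,2-shift of a cyclobutane carbon (semipinacol ring expansion driven by strain release and the silyloxy donor), so ring B, the cyclopentanone and the spiro centre form together; the tether puts C9 on one alkene face and the shift occurs on the other, so C26 ends cis to the C10 oxygen and, from the Z alkene, the C6 chain ends cis to C26; the closest known reaction type is the Prins–pinacol ring-enlarging annulation of 1-alkenylcycloalkanol silyl ethers with acetals or aldehydes.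

**Step 9**
Reactants: 14 hydroxy ketone
Product: 15 (5R,6S,10S)-6-[3-(benzyloxy)propyl]-10-hydroxy-10-methylspiro[4.5]decane-1,7-dione
Conditions: Dess–Martin periodinane, NaHCO3, CH2Cl2, 25 °C
Reagents that add atoms: none
Why: Dess–Martin oxidation of the secondary C7 carbinol under buffered non-basic conditions, which avoid retro-aldol cleavage of the tertiary β-hydroxy ketone and do not epimerise C6.

**Step 10**
Reactants: 15 diketone
Product: 16 (1R,5S,6S,10S)-6-[3-(benzyloxy)propyl]-1,10-dihydroxy-10-methylspiro[4.5]decan-7-one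
Conditions: Me4NBH(OAc)3, MeCN/AcOH, −30 °C
Reagents that add atoms: none
Why: Evans–Saksena reduction, in which the borohydride exchanges onto the C10 hydroxyl and delivers hydride intramolecularly to the C10 face of the C26 ketone, giving the 1,3-anti diol (C26–OH cis to C6); the C7 ketone has no β-hydroxyl and is not reduced.

**Step 11**
Reactants: 16 diol ketone
Product: 17 (1R,5S,6S,10S)-6-[3-(benzyloxy)propyl]-10-hydroxy-10-methyl-7-oxospiro[4.5]decan-1-yl benzoate
Conditions: BzCl, pyridine, DMAP (cat.), CH2Cl2, 0 → 25 °C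
Reagents that add atoms: benzoyl chloride O=C(Cl)c1ccccc1
Why: Selective acylation of the secondary alcohol (the tertiary one is inert) masks C26–OH so that it can neither form a hemiketal with the C7 ketone nor compete in step 13.

**Step 12**
Reactants: 17 benzoate
Product: 18 (1R,5S,6S,10S)-10-hydroxy-6-(3-hydroxypropyl)-10-methyl-7-oxospiro[4.5]decan-1-yl benzoate
Conditions: H2 (1 atm), Pd/C, EtOAc, 25 °C
Reagents that add atoms: none
Why: Hydrogenolysis of the benzyl ether; no alkene is present at this stage and the ketone and benzoate are inert.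

**Step 13**
Reactants: 18 hydroxy ketone; 19 ethyl diazo(diethoxyphosphoryl)acetate
Product: 20 ethyl 2-{3-[(1R,5S,6S,10S)-1-(benzoyloxy)-10-hydroxy-10-methyl-7-oxospiro[4.5]decan-6-yl]propoxy}-2-(diethoxyphosphoryl)acetate (both epimers at the phosphonate carbon)
Conditions: Rh2(OAc)4 (2 mol %), benzene, 80 °C
Reagents that add atoms: none
Why: Rhodium carbenoid O–H insertion into the unhindered primary alcohol (the buried tertiary OH does not compete) installs the α-alkoxy phosphonoacetate, whose new centre is lost in step 14.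

**Step 14**
Reactants: 20 α-alkoxy phosphonoacetate
Product: 21 oxepine ester (ring B fused at C6–C7 to a 2,3,4,5-tetrahydrooxepine; enol ether C2=C7; CO2Et on C2; C26 benzoate)
Conditions: NaH (1.05 equiv), THF, 0 → 25 °C
Reagents that add atoms: none
Why: Intramolecular Horner–Wadsworth–Emmons olefination with the C7 ketone closes a seven-membered cyclic enol ether whose ring forces the enol oxygen cis to C6 and the ester (future C1) cis to C8, locking the geometry of the tetrasubstituted alkene; one equivalent of base limits C6 epimerisation.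

**Step 15**
Reactants: 21 oxepine ester
Product: 22 oxepine carboxylic acid (CO2H on C2; C26–OH free)
Conditions: LiOH, THF/MeOH/H2O, 40 °C; pH 4 work-up (dilute HCl)
Reagents that add atoms: lithium hydroxide [Li+].[OH-]
Why: Saponification of the α-alkoxy acrylate (and of the benzoate) gives the acid, so that C1 enters the nickel step as a carboxylate with neither an electrophilic ester nor an allylic or β-positioned C–O leaving group.

**Step 16**
Reactants: 22 oxepine acid
Product: 23 ring-opened (E)-acid (C7=C2(CH3)CO2H; CH3 cis to C6; 3-hydroxypropyl on C6)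
Conditions: MeMgBr (10 equiv), NiCl2(PCy3)2 (10 mol %), toluene/THF, 80 °C
Reagents that add atoms: methylmagnesium bromide C[Mg]Br
Why: Wenkert-type nickel-catalysed Kumada coupling of a cyclic enol ether, in which zerovalent nickel inserts into the vinylic C–O bond (assisted by the neighbouring magnesium carboxylate) and CH3 replaces oxygen with retention, so CH3 is cis to C6 and the carboxyl cis to C8, while the ring opening releases the 3-hydroxypropyl chain.

**Step 17**
Reactants: 23 (E)-acid
Product: 24 tetraol (C1H2OH; C3–OH; C26–OH; C10–OH)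
Conditions: LiAlH4, THF, 0 → 25 °C
Reagents that add atoms: none
Why: LiAlH4 reduces the carboxylic acid to the primary allylic alcohol by 1,2-hydride delivery without touching the hindered tetrasubstituted alkene, so its geometry is kept.

**Step 18**
Reactants: 24 tetraol
Product: 25 C1,C3-bis(triethylsilyl) ether of 24
Conditions: Et3SiCl (2.2 equiv), imidazole, CH2Cl2, −40 °C
Reagents that add atoms: chlorotriethylsilane CC[Si](Cl)(CC)CC
Why: Silylation is selective for the two primary hydroxyls over the neopentylic secondary (C26) and tertiary (C10) ones.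

**Step 19**
Reactants: 25 bis-TES ether; 26 (diethoxyphosphoryl)acetic acid
Product: 27 C26 (diethoxyphosphoryl)acetate of 25
Conditions: DCC, DMAP (cat.), CH2Cl2, 25 °C
Reagents that add atoms: none
Why: Steglich esterification of the only acylable hydroxyl (C26–OH); the tertiary C10–OH does not react.

**Step 20**
Reactants: 27 phosphonoacetate
Product: 28 C26 diazo(diethoxyphosphoryl)acetate of 25
Conditions: 4-acetamidobenzenesulfonyl azide, DBU, MeCN, 0 °C
Reagents that add atoms: 4-acetamidobenzenesulfonyl azide CC(=O)Nc1ccc(cc1)S(=O)(=O)N=[N+]=[N-]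
Why: Regitz diazo transfer to the doubly activated methylene.

**Step 21**
Reactants: 28 diazo ester
Product: 29 cis-fused α-(diethoxyphosphoryl) γ-lactone (O26–C27(=O)–C15H[P(O)(OEt)2]–C14; epimers at C15)
Conditions: Rh2(OAc)4 (2 mol %), benzene, 80 °C, slow addition
Reagents that add atoms: none
Why: Rhodium carbenoid 1,5 C–H insertion into the C14 methylene (C11 carries no hydrogen) forms the γ-lactone, and because a five/five ring fusion can only be cis, C14 is set cis to the C26 oxygen; the tertiary C10–OH lies anti to the ester and is shielded by the spiro centre.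

**Step 22**
Reactants: 30 6-methylhept-5-en-2-one
Product: 32 6-methylhepta-1,5-dien-2-yl trifluoromethanesulfonate, via lithium enolate 31 (not isolated)
Conditions: LDA, THF, −78 °C; then PhNTf2, −78 → 0 °C
Reagents that add atoms: N-phenylbis(trifluoromethanesulfonimide) O=S(=O)(N(c1ccccc1)S(=O)(=O)C(F)(F)F)C(F)(F)F
Why: Kinetic deprotonation of the methyl ketone at CH3 and O-triflation give the terminal enol triflate.

**Step 23**
Reactants: 32 dienyl triflate; 33 (E)-2-(3,3-diethoxyprop-1-en-1-yl)-4,4,5,5-tetramethyl-1,3,2-dioxaborolane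
Product: 35 (2E)-8-methyl-4-methylidenenona-2,7-dienal, via diethyl acetal 34 (not isolated)
Conditions: Pd(PPh3)4 (5 mol %), K3PO4, dioxane/H2O, 60 °C; then 1 M HCl, THF, 0 °C
Reagents that add atoms: water O
Why: Suzuki–Miyaura coupling proceeds with retention of the E boronate geometry (sets the C17=C18 alkene) and mild acid hydrolysis of the acetal releases the aldehyde.

**Step 24**
Reactants: 29 phosphono lactone; 35 dienal
Product: 36 (15E,17E)-alkylidene lactone (C15=C16H–CH=CH–C(=CH2)CH2CH2CH=C(CH3)2 on the lactone α-carbon)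
Conditions: LiCl, DBU, MeCN, 0 → 25 °C
Reagents that add atoms: none
Why: Masamune–Roush Horner–Wadsworth–Emmons olefination of the α-phosphono lactone with the unhindered aldehyde gives the E-alkylidene lactone (dienyl chain anti to the lactone carbonyl, hence cis to C14), the thermodynamically preferred geometry.

**Step 25**
Reactants: 36 alkylidene lactone
Product: 37 diol (C27H2OH and C26–OH; C1 and C3 still OTES)
Conditions: i-Bu2AlH (5 equiv), CH2Cl2, −78 → −20 °C
Reagents that add atoms: none
Why: DIBAL reduces the lactone by 1,2-hydride addition through the lactol to the allylic 1,4-diol and leaves the silyl ethers and the triene untouched.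

**Step 26**
Reactants: 37 diol
Product: 38 C27 tert-butyldimethylsilyl ether of 37
Conditions: t-BuMe2SiCl (1.1 equiv), imidazole, CH2Cl2, −20 °C
Reagents that add atoms: tert-butyldimethylsilyl chloride CC(C)(C)[Si](C)(C)Cl
Why: Selective silylation of the primary allylic hydroxyl over the hindered secondary and tertiary ones protects C27 against the later allylic oxidation.

**Step 27**
Reactants: 38 mixed silyl ether
Product: 39 C27 TBS ether carrying free C1–OH and C3–OH
Conditions: PPTS (0.2 equiv), MeOH/CH2Cl2, 0 °C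
Reagents that add atoms: none
Why: Acid-catalysed methanolysis removes the two primary triethylsilyl ethers far faster than the tert-butyldimethylsilyl ether.

**Step 28**
Reactants: 39 tetraol mono-TBS ether
Product: 40 C27 TBS ether of the target (C1 = CHO)
Conditions: MnO2 (activated), CH2Cl2, 25 °C, dark
Reagents that add atoms: none
Why: MnO2 oxidises only the allylic C1 alcohol (the C3 primary and C26 secondary alcohols are not allylic and C27 is silylated) and does not disturb the alkene geometry.

**Step 29**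
Reactants: 40 silyl-protected enal
Product: 41 target CNP0246965.4
Conditions: Bu4NF, AcOH, THF, 0 → 25 °C
Reagents that add atoms: none
Why: Buffered fluoride desilylation frees the C27 hydroxyl without affecting the enal, the triene or the stereocentres.

**Compound list**
1 | geraniol, (2E)-3,7-dimethylocta-2,6-dien-1-ol | CC(C)=CCC/C(C)=C/CO | starting material
2 | (2S,3S)-2,3-epoxygeraniol | CC(C)=CCC[C@]1(C)O[C@H]1CO | intermediate
3 | (2R,3S)-2-(chloromethyl)-3-methyl-3-(4-methylpent-3-en-1-yl)oxirane | CC(C)=CCC[C@]1(C)O[C@H]1CCl | intermediate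
4 | benzyl 3-bromopropyl ether | BrCCCOCc1ccccc1 | starting material
5 | dilithium alkynide alkoxide of (3S)-3,7-dimethyloct-6-en-1-yn-3-ol (not isolated) | [Li+].[Li+].[C-]#C[C@@](C)([O-])CCC=C(C)C | intermediate
6 | (6S)-1-(benzyloxy)-6,10-dimethylundec-9-en-4-yn-6-ol | CC(C)=CCC[C@](C)(O)C#CCCCOCc1ccccc1 | intermediate
7 | (4Z,6S)-1-(benzyloxy)-6,10-dimethyl-5-(tributylstannyl)undeca-4,9-dien-6-ol | CC(C)=CCC[C@](C)(O)/C(=C/CCCOCc1ccccc1)[Sn](CCCC)(CCCC)CCCC | intermediate
8 | cyclobutanone | O=C1CCC1 | starting material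
9 | dilithium alkenyl alkoxide from 7 (not isolated) | [Li+].[Li+].CC(C)=CCC[C@](C)([O-])/[C-]=C/CCCOCc1ccccc1 | intermediate
10 | 1-[(4Z,6S)-1-(benzyloxy)-6-hydroxy-6,10-dimethylundeca-4,9-dien-5-yl]cyclobutan-1-ol | CC(C)=CCC[C@](C)(O)/C(=C/CCCOCc1ccccc1)C2(O)CCC2 | intermediate
11 | (8S,9Z)-9-[4-(benzyloxy)butylidene]-8-methyl-8-(4-methylpent-3-en-1-yl)-6,6-di(propan-2-yl)-5,7-dioxa-6-silaspiro[3.5]nonane | CC(C)=CCC[C@]1(C)O[Si](C(C)C)(C(C)C)OC2(CCC2)/C1=C\CCCOCc3ccccc3 | intermediate
12 | 3-[(8S,9Z)-9-[4-(benzyloxy)butylidene]-8-methyl-6,6-di(propan-2-yl)-5,7-dioxa-6-silaspiro[3.5]nonan-8-yl]propanal | O=CCC[C@]1(C)O[Si](C(C)C)(C(C)C)OC2(CCC2)/C1=C\CCCOCc3ccccc3 | intermediate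
13 | chlorodi(propan-2-yl)silyl ether of 14 at the tertiary oxygen (not isolated) | C1CC[C@]2([C@H](CCCOCc3ccccc3)[C@@H](O)CC[C@]2(C)O[Si](Cl)(C(C)C)C(C)C)C1=O | intermediate
14 | (5R,6S,9S,10S)-10-[3-(benzyloxy)propyl]-6,9-dihydroxy-6-methylspiro[4.5]decan-1-one | C1CC[C@]2([C@H](CCCOCc3ccccc3)[C@@H](O)CC[C@]2(C)O)C1=O | intermediate
15 | (5R,6S,10S)-6-[3-(benzyloxy)propyl]-10-hydroxy-10-methylspiro[4.5]decane-1,7-dione | C1CC[C@]2([C@H](CCCOCc3ccccc3)C(=O)CC[C@]2(C)O)C1=O | intermediate
16 | (1R,5S,6S,10S)-6-[3-(benzyloxy)propyl]-1,10-dihydroxy-10-methylspiro[4.5]decan-7-one | C1CC[C@]2([C@H](CCCOCc3ccccc3)C(=O)CC[C@]2(C)O)[C@@H]1O | intermediate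
17 | (1R,5S,6S,10S)-6-[3-(benzyloxy)propyl]-10-hydroxy-10-methyl-7-oxospiro[4.5]decan-1-yl benzoate | C1CC[C@]2([C@H](CCCOCc3ccccc3)C(=O)CC[C@]2(C)O)[C@@H]1OC(=O)c4ccccc4 | intermediate
18 | (1R,5S,6S,10S)-10-hydroxy-6-(3-hydroxypropyl)-10-methyl-7-oxospiro[4.5]decan-1-yl benzoate | C1CC[C@]2([C@H](CCCO)C(=O)CC[C@]2(C)O)[C@@H]1OC(=O)c3ccccc3 | intermediate
19 | ethyl diazo(diethoxyphosphoryl)acetate | CCOC(=O)C(=[N+]=[N-])P(=O)(OCC)OCC | starting material
20 | ethyl 2-{3-[(1R,5S,6S,10S)-1-(benzoyloxy)-10-hydroxy-10-methyl-7-oxospiro[4.5]decan-6-yl]propoxy}-2-(diethoxyphosphoryl)acetate (epimers at the phosphonate carbon) | C1CC[C@]2([C@H](CCCOC(C(=O)OCC)P(=O)(OCC)OCC)C(=O)CC[C@]2(C)O)[C@@H]1OC(=O)c3ccccc3 | intermediate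
21 | oxepine ester: ring B fused at C6–C7 to a 2,3,4,5-tetrahydrooxepine, enol ether C2=C7, CO2Et on C2, C26 benzoate, centres as in 18 | C1CC[C@]2([C@@H]3CCCOC(C(=O)OCC)=C3CC[C@]2(C)O)[C@@H]1OC(=O)c4ccccc4 | intermediate
22 | oxepine carboxylic acid (21 with CO2H and free C26–OH) | C1CC[C@]2([C@@H]3CCCOC(C(=O)O)=C3CC[C@]2(C)O)[C@@H]1O | intermediate
23 | ring-opened (E)-acid: C7=C2(CH3)CO2H with CH3 cis to C6, 3-hydroxypropyl on C6, C26–OH, C10–OH | C1CC[C@]2([C@H](CCCO)/C(=C(\C)C(=O)O)CC[C@]2(C)O)[C@@H]1O | intermediate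
24 | tetraol: 23 with C1H2OH in place of CO2H | C1CC[C@]2([C@H](CCCO)/C(=C(\C)CO)CC[C@]2(C)O)[C@@H]1O | intermediate
25 | C1,C3-bis(triethylsilyl) ether of 24 | C1CC[C@]2([C@H](CCCO[Si](CC)(CC)CC)/C(=C(\C)CO[Si](CC)(CC)CC)CC[C@]2(C)O)[C@@H]1O | intermediate
26 | (diethoxyphosphoryl)acetic acid | OC(=O)CP(=O)(OCC)OCC | starting material
27 | C26 (diethoxyphosphoryl)acetate of 25 | C1CC[C@]2([C@H](CCCO[Si](CC)(CC)CC)/C(=C(\C)CO[Si](CC)(CC)CC)CC[C@]2(C)O)[C@@H]1OC(=O)CP(=O)(OCC)OCC | intermediate
28 | C26 diazo(diethoxyphosphoryl)acetate of 25 | C1CC[C@]2([C@H](CCCO[Si](CC)(CC)CC)/C(=C(\C)CO[Si](CC)(CC)CC)CC[C@]2(C)O)[C@@H]1OC(=O)C(=[N+]=[N-])P(=O)(OCC)OCC | intermediate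
29 | cis-fused α-(diethoxyphosphoryl) γ-lactone (epimers at C15) | O=C3C(P(=O)(OCC)OCC)[C@@H]1CC[C@]2([C@H](CCCO[Si](CC)(CC)CC)/C(=C(\C)CO[Si](CC)(CC)CC)CC[C@]2(C)O)[C@@H]1O3 | intermediate
30 | 6-methylhept-5-en-2-one | CC(=O)CCC=C(C)C | starting material
31 | lithium 6-methylhepta-1,5-dien-2-olate (not isolated) | C=C([O-])CCC=C(C)C.[Li+] | intermediate
32 | 6-methylhepta-1,5-dien-2-yl trifluoromethanesulfonate | C=C(OS(=O)(=O)C(F)(F)F)CCC=C(C)C | intermediate
33 | (E)-2-(3,3-diethoxyprop-1-en-1-yl)-4,4,5,5-tetramethyl-1,3,2-dioxaborolane | CCOC(OCC)/C=C/B1OC(C)(C)C(C)(C)O1 | starting material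
34 | (2E)-1,1-diethoxy-8-methyl-4-methylidenenona-2,7-diene (not isolated) | CCOC(OCC)/C=C/C(=C)CCC=C(C)C | intermediate
35 | (2E)-8-methyl-4-methylidenenona-2,7-dienal | O=C/C=C/C(=C)CCC=C(C)C | intermediate
36 | (15E,17E)-alkylidene lactone | O=C3/C(=C/C=C/C(=C)CCC=C(C)C)[C@@H]1CC[C@]2([C@H](CCCO[Si](CC)(CC)CC)/C(=C(\C)CO[Si](CC)(CC)CC)CC[C@]2(C)O)[C@@H]1O3 | intermediate
37 | C26,C27-diol with C1 and C3 as TES ethers | OC/C(=C/C=C/C(=C)CCC=C(C)C)[C@@H]1CC[C@]2([C@H](CCCO[Si](CC)(CC)CC)/C(=C(\C)CO[Si](CC)(CC)CC)CC[C@]2(C)O)[C@@H]1O | intermediate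
38 | C27 tert-butyldimethylsilyl ether of 37 | CC(C)(C)[Si](C)(C)OC/C(=C/C=C/C(=C)CCC=C(C)C)[C@@H]1CC[C@]2([C@H](CCCO[Si](CC)(CC)CC)/C(=C(\C)CO[Si](CC)(CC)CC)CC[C@]2(C)O)[C@@H]1O | intermediate
39 | C27 TBS ether with free C1–OH and C3–OH | CC(C)(C)[Si](C)(C)OC/C(=C/C=C/C(=C)CCC=C(C)C)[C@@H]1CC[C@]2([C@H](CCCO)/C(=C(\C)CO)CC[C@]2(C)O)[C@@H]1O | intermediate
40 | C27 TBS ether of the target | CC(C)(C)[Si](C)(C)OC/C(=C/C=C/C(=C)CCC=C(C)C)[C@@H]1CC[C@]2([C@H](CCCO)/C(=C(\C)C=O)CC[C@]2(C)O)[C@@H]1O | intermediate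
41 | CNP0246965.4 | C=C(/C=C/C=C(/CO)[C@@H]1CC[C@]2([C@H](CCCO)/C(=C(\C)C=O)CC[C@]2(C)O)[C@@H]1O)CCC=C(C)C | target

**Totals**
Total step count: 29. Longest linear sequence: 27 (steps 1–21 and 24–29, from geraniol); steps 22–23 make dienal 35.

**Three steps most likely to fail, each with a fallback**

Step 8 (Prins–semipinacol cascade). Risks are ionisation of the two allylic C–O bonds, trapping of the C11 cation by the benzyl ether oxygen, and loss of the C6 proton instead of ring expansion. The fallback changes the initiator from a Lewis-acid-bound aldehyde to a softer thionium ion and sets out from 12. Thioacetalisation (PhSH, MgBr2·OEt2, CH2Cl2) gives the bis(phenylthio)acetal F1. Dimethyl(methylthio)sulfonium tetrafluoroborate in CH2Cl2 at −45 °C generates the thionium ion, which triggers the same cyclisation and ring expansion to the fluorosilyl ether F2, and HF work-up gives the phenylthio spiro ketone F3. Oxidation with NaIO4 gives the sulfoxide F4, Pummerer rearrangement (trifluoroacetic anhydride, 2,6-lutidine) gives the α-(trifluoroacetoxy) sulfide F5, and aqueous NaHCO3 hydrolysis returns the route at 15 (14 is bypassed).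

Step 16 (nickel-catalysed C–O methylation of a tetrasubstituted enol ether). Risks are slow oxidative addition, methyl addition to the carboxylate and alkene isomerisation. The fallback gives up the ring-locked approach for a 1,3-hydroxyl transposition and sets out from 16, so that steps 11–17 are not run. Excess isopropenylmagnesium bromide with CeCl3 (THF, −78 → 0 °C) adds to the C7 ketone to give the tertiary allylic alcohol F6. Ph3SiOReO3 (5 mol %, Et2O, 0 °C) transposes the hydroxyl to the primary allylic alcohol F7, which forms together with its geometric isomer; the isomers are separated and the unwanted one is re-equilibrated with the same reversible rhenium catalyst. Reductive debenzylation of F7 (lithium 4,4'-di-tert-butylbiphenylide, THF, −78 °C) returns the route at 24. This fallback is not stereospecific at the C7=C2 alkene.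

Step 21 (carbenoid C–H insertion). Risks are β-lactone formation by insertion into the C26–H bond, O–H insertion at the C10 hydroxyl and low reactivity of the phosphoryl carbenoid. The fallback functionalises C14 through the ketone enolate and sets out from 25. Dess–Martin oxidation gives the C26 ketone F8. LiHMDS (2.2 equiv) and ethyl bromoacetate alkylate C14, the only enolisable position, to give the keto ester F9 (the acetate arm prefers the face away from C10 and the C14 epimers equilibrate). Hydroxyl-directed reduction with Me4NBH(OAc)3 as in step 10 gives the hydroxy ester F10, and only the cis isomer lactonises (PPTS, benzene) to the γ-lactone F11. Aldol addition of its lithium enolate to 35 gives the β-hydroxy lactone F12, and elimination of its mesylate F13 (MsCl, Et3N; DBU) returns the route at 36.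

**Further compounds**
F1 | step 8 | bis(phenylthio)acetal of aldehyde 12 | c4ccccc4SC(Sc5ccccc5)CC[C@]1(C)O[Si](C(C)C)(C(C)C)OC2(CCC2)/C1=C\CCCOCc3ccccc3
F2 | step 8 | fluorodi(propan-2-yl)silyl ether of F3 at the tertiary oxygen | C1CC[C@]2([C@H](CCCOCc3ccccc3)C(Sc4ccccc4)CC[C@]2(C)O[Si](F)(C(C)C)C(C)C)C1=O
F3 | step 8 | C7 phenylthio analogue of 14 | C1CC[C@]2([C@H](CCCOCc3ccccc3)C(Sc4ccccc4)CC[C@]2(C)O)C1=O
F4 | step 8 | sulfoxide of F3 | C1CC[C@]2([C@H](CCCOCc3ccccc3)C(S(=O)c4ccccc4)CC[C@]2(C)O)C1=O
F5 | step 8 | C7 α-(trifluoroacetoxy) phenyl sulfide | C1CC[C@]2([C@H](CCCOCc3ccccc3)C(OC(=O)C(F)(F)F)(Sc4ccccc4)CC[C@]2(C)O)C1=O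
F6 | step 16 | C7 isopropenyl carbinol from 16 | C1CC[C@]2([C@H](CCCOCc3ccccc3)C(O)(C(C)=C)CC[C@]2(C)O)[C@@H]1O
F7 | step 16 | C3 benzyl ether of 24 | C1CC[C@]2([C@H](CCCOCc3ccccc3)/C(=C(\C)CO)CC[C@]2(C)O)[C@@H]1O
F8 | step 21 | C26 ketone from 25 | C1CC[C@]2([C@H](CCCO[Si](CC)(CC)CC)/C(=C(\C)CO[Si](CC)(CC)CC)CC[C@]2(C)O)C1=O
F9 | step 21 | C14 (ethoxycarbonyl)methyl ketone | CCOC(=O)C[C@@H]1CC[C@]2([C@H](CCCO[Si](CC)(CC)CC)/C(=C(\C)CO[Si](CC)(CC)CC)CC[C@]2(C)O)C1=O
F10 | step 21 | cis hydroxy ester from F9 | CCOC(=O)C[C@@H]1CC[C@]2([C@H](CCCO[Si](CC)(CC)CC)/C(=C(\C)CO[Si](CC)(CC)CC)CC[C@]2(C)O)[C@@H]1O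
F11 | step 21 | cis-fused γ-lactone (29 with H in place of the phosphoryl group) | O=C3C[C@@H]1CC[C@]2([C@H](CCCO[Si](CC)(CC)CC)/C(=C(\C)CO[Si](CC)(CC)CC)CC[C@]2(C)O)[C@@H]1O3
F12 | step 21 | β-hydroxy lactone from F11 and 35 | O=C3C(C(O)/C=C/C(=C)CCC=C(C)C)[C@@H]1CC[C@]2([C@H](CCCO[Si](CC)(CC)CC)/C(=C(\C)CO[Si](CC)(CC)CC)CC[C@]2(C)O)[C@@H]1O3
F13 | step 21 | mesylate of F12 | O=C3C(C(OS(C)(=O)=O)/C=C/C(=C)CCC=C(C)C)[C@@H]1CC[C@]2([C@H](CCCO[Si](CC)(CC)CC)/C(=C(\C)CO[Si](CC)(CC)CC)CC[C@]2(C)O)[C@@H]1O3
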